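**Plan**

1. The target is a symmetrical dibenzyl ether. The first retrosynthetic cut is the central CH2–O–CH2 bond, which gives two molecules of one benzyl alcohol.
2. In that half, ring A carries the CH2O carbon on C1 and the diarylmethane carbon on C2 (Br on C3, OH on C4 and C5, H on C6). Linking these two ortho carbons through the oxygen gives a 1-arylphthalan, so the second cut is the diarylmethyl C–O bond of that phthalan.
3. Ring A of the phthalan is cut at C1–C2 and C3–C4. C1, C6, C5 and C4 are C2, C3, C4 and C5 of a 4-methoxyfuran, and C2 and C3 are the carbons of a bromoalkyne on a CH2–O–CH(Ar) tether.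
4. Forward: vanillin gives the ring B aldehyde and then a propargylic acetate; 4-bromofurfural gives 4-methoxyfurfuryl alcohol. Copper-catalysed etherification joins them, the alkyne is brominated, and heating closes ring A and the dihydrofuran ring together. Reductive phthalan opening, demethylation and dimerisation finish the route.
5. Stereochemistry: the target is achiral. The only stereocentre on the way (the aryl-bearing carbon made in step 3) is carried as the racemate and becomes a CH2 group in step 10.

Key step: step 8

Remark on the chemistry: the 4-methoxyfurans 9, 10 and 12 are acid-labile enol ethers; neutral to basic work-up and chromatography on Et3N-washed silica are assumed for them.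

**Route**

Step 1
Reactants: 1 vanillin
Product: 2 2,3-dibromo-4-hydroxy-5-methoxybenzaldehyde
Conditions: Br2 (2.2 equiv), Fe powder (cat.), NaOAc, AcOH, rt
Reagents that add atoms: bromine, BrBr
Why: Electrophilic aromatic bromination, in which the first bromine enters ortho to the free hydroxyl and the second, helped by FeBr3 formed from the iron, enters para to the methoxy group, the established outcome for vanillin.

Step 2
Reactants: 2 2,3-dibromo-4-hydroxy-5-methoxybenzaldehyde
Product: 3 2,3-dibromo-4,5-dimethoxybenzaldehyde
Conditions: MeI, K2CO3, DMF, rt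
Reagents that add atoms: iodomethane, CI
Why: Williamson O-methylation of the acidic bromophenol, with a base too weak to touch the aldehyde.

Step 3
Reactants: 3 2,3-dibromo-4,5-dimethoxybenzaldehyde; 4 ethynylmagnesium bromide
Product: 6 1-(2,3-dibromo-4,5-dimethoxyphenyl)prop-2-yn-1-yl acetate (racemic), via bromomagnesium propargylic alkoxide 5 (not isolated)
Conditions: THF, 0 °C → rt; then Ac2O, 0 °C → rt
Reagents that add atoms: acetic anhydride, CC(=O)OC(C)=O
Why: Grignard 1,2-addition of the alkynyl nucleophile followed by acylation of the magnesium alkoxide in the same flask; an alkynyl Grignard does not exchange with aryl bromides, and the new centre is racemic, which is immaterial because it is erased in step 10.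

Step 4
Reactants: 7 4-bromo-2-furaldehyde
Product: 8 (4-bromofuran-2-yl)methanol
Conditions: NaBH4, MeOH, 0 °C
Reagents that add atoms: none
Why: Borohydride reduction of the aldehyde, which leaves the furyl bromide untouched.

Step 5
Reactants: 8 (4-bromofuran-2-yl)methanol
Product: 9 (4-methoxyfuran-2-yl)methanol
Conditions: NaOMe (5 equiv), CuBr (10 mol%), MeOH–DMF, 90 °C; basic work-up
Reagents that add atoms: sodium methoxide, C[O-].[Na+]
Why: Ullmann-type methoxylation catalysed by monovalent copper, a reaction established for 3-bromofuran and 3-bromothiophene, in which the large excess of methoxide outcompetes the substrate's own alkoxide.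

Step 6
Reactants: 6 1-(2,3-dibromo-4,5-dimethoxyphenyl)prop-2-yn-1-yl acetate; 9 (4-methoxyfuran-2-yl)methanol
Product: 10 2-({[1-(2,3-dibromo-4,5-dimethoxyphenyl)prop-2-yn-1-yl]oxy}methyl)-4-methoxyfuran (racemic)
Conditions: CuOTf·0.5C6H6 (5 mol%), 2,6-bis(4,4-dimethyl-4,5-dihydrooxazol-2-yl)pyridine (10 mol%), i-Pr2NEt, 9 (1.5 equiv), THF, −10 °C → rt, argon
Reagents that add atoms: none
Why: Copper-catalysed propargylic etherification of a 1-aryl propargylic ester with a terminal alkyne: the copper acetylide loses acetate to form a copper allenylidene, which the primary alcohol attacks at the γ-carbon under amine base, so the acid-labile methoxyfuran never meets acid and no furfuryl halide is needed.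

Step 7
Reactants: 10 2-({[1-(2,3-dibromo-4,5-dimethoxyphenyl)prop-2-yn-1-yl]oxy}methyl)-4-methoxyfuran
Product: 12 2-({[3-bromo-1-(2,3-dibromo-4,5-dimethoxyphenyl)prop-2-yn-1-yl]oxy}methyl)-4-methoxyfuran (racemic), via lithium acetylide 11 (not isolated)
Conditions: LiN(SiMe3)2, THF, −78 °C; then BrCl2C–CCl2Br, −78 → −20 °C
Reagents that add atoms: 1,2-dibromo-1,1,2,2-tetrachloroethane, ClC(Cl)(Br)C(Cl)(Cl)Br
Why: Deprotonation of the terminal alkyne and electrophilic bromination of the lithium acetylide; the silylamide does not exchange with aryl bromides, and this mild bromine donor spares the electron-rich furan, which NBS/AgNO3 would attack.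

Step 8
Reactants: 12 2-({[3-bromo-1-(2,3-dibromo-4,5-dimethoxyphenyl)prop-2-yn-1-yl]oxy}methyl)-4-methoxyfuran
Product: 14 7-bromo-1-(2,3-dibromo-4,5-dimethoxyphenyl)-5-methoxy-1,3-dihydroisobenzofuran-6-ol (racemic), via oxa-bridged cycloadduct 13 (not isolated)
Conditions: PhMe (0.02 M), BHT (cat.), 110–130 °C, sealed tube, argon
Reagents that add atoms: none
Why: The furan acts as the diene in a concerted intramolecular [4+2] cycloaddition: its C2 bonds to the internal alkyne carbon and its C5 to the bromine-bearing carbon, giving oxanorbornadiene 13; the closest known reaction is the intramolecular Diels–Alder reaction of furfuryl propargyl ethers with aromatisation to hydroxy-dihydroisobenzofurans. The six-membered carbocycle (ring A) closes by the cycloaddition itself, and the five-membered dihydrofuran closes in the same event because the three-atom CH2–O–CH(Ar) tether spans the two carbons that become C1 and C2 of ring A. In 13 the C–O bond at the quaternary bridgehead (former furan C2) ionises, since the resulting cation is conjugated through the enol ether to the methoxy oxygen, and loss of the proton from the other bridgehead gives the phenol. No stereocentre is created that survives: the bridgehead centres of 13 become aromatic carbons and the benzylic centre is an untouched racemic spectator. The step needs regiocontrol twice, and the substrate supplies it: the short tether allows only one pairing of furan and alkyne carbons, and the 4-methoxy group decides which bridge bond breaks, so the hydroxyl ends next to bromine and the methoxy next to the hydroxyl. The electron-rich methoxyfuran, the aryl group on the tether and the irreversible aromatisation should drive the reaction, and the bromoalkyne delivers the C3 bromine of ring A directly.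

Step 9
Reactants: 14 7-bromo-1-(2,3-dibromo-4,5-dimethoxyphenyl)-5-methoxy-1,3-dihydroisobenzofuran-6-ol
Product: 15 7-bromo-1-(2,3-dibromo-4,5-dimethoxyphenyl)-5-methoxy-1,3-dihydroisobenzofuran-6-yl acetate (racemic)
Conditions: Ac2O, pyridine, DMAP (cat.), CH2Cl2, rt
Reagents that add atoms: acetic anhydride, CC(=O)OC(C)=O
Why: DMAP-catalysed acylation of the phenol; the acetate removes the para-hydroxyl donation that would otherwise labilise the CH2–O bond of the phthalan in the next step.

Step 10
Reactants: 15 7-bromo-1-(2,3-dibromo-4,5-dimethoxyphenyl)-5-methoxy-1,3-dihydroisobenzofuran-6-yl acetate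
Product: 17 2-bromo-3-[(2,3-dibromo-4,5-dimethoxyphenyl)methyl]-4-(hydroxymethyl)-6-methoxyphenol, via acetoxy benzyl alcohol 16 (not isolated)
Conditions: Et3SiH, CF3CO2H, CH2Cl2, 0 °C → rt; evaporate; then K2CO3, MeOH, 0 °C → rt
Reagents that add atoms: none
Why: Ionic hydrogenation, in which the acid ionises the doubly benzylic C1–O bond to a diarylmethyl cation (stabilised by the para methoxy groups of both rings) that the silane reduces, while the primary benzylic C–O bond stays intact; base-catalysed methanolysis then frees the phenol and any trifluoroacetate ester, and the stereocentre is gone.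

Step 11
Reactants: 17 2-bromo-3-[(2,3-dibromo-4,5-dimethoxyphenyl)methyl]-4-(hydroxymethyl)-6-methoxyphenol
Product: 19 3-bromo-4-[(2,3-dibromo-4,5-dihydroxyphenyl)methyl]-5-(hydroxymethyl)benzene-1,2-diol, via tetrahydroxy benzyl bromide 18 (not isolated)
Conditions: BBr3 (8 equiv), CH2Cl2, −78 °C → rt; then H2O–THF, 0 °C → rt
Reagents that add atoms: water, O (oxygen of the benzylic hydroxyl of 19); boron tribromide, BrB(Br)Br (only the benzylic bromine of intermediate 18)
Why: Lewis-acid cleavage of the three aryl methyl ethers with exchange of the benzylic hydroxyl for bromide, after which the para-hydroxybenzyl bromide is hydrolysed through its quinone methide on aqueous quench, the usual course in bromophenol chemistry; aryl bromides and the diarylmethane are inert.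

Step 12
Reactants: 19 3-bromo-4-[(2,3-dibromo-4,5-dihydroxyphenyl)methyl]-5-(hydroxymethyl)benzene-1,2-diol (two molecules)
Product: 20 5,5'-[oxybis(methylene)]bis{3-bromo-4-[(2,3-dibromo-4,5-dihydroxyphenyl)methyl]benzene-1,2-diol}
Conditions: TsOH·H2O (5 mol%), dry 1,4-dioxane (0.5 M), MgSO4, 40 °C, argon
Reagents that add atoms: none
Why: Acid-promoted dehydrative etherification of a para-hydroxybenzyl alcohol, as in the self-condensation of 4-hydroxybenzyl and vanillyl alcohols: the C4 hydroxyl para to the CH2OH group lets water leave as a quinone methide-type cation, the primary hydroxyl of a second molecule captures it, and growth should stop at the dimer because the ether has no aliphatic hydroxyl left and the brominated, hindered ring carbons are poor nucleophiles.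

**Compound list**

1 | vanillin (4-hydroxy-3-methoxybenzaldehyde) | COc1cc(C=O)ccc1O | starting material
2 | 2,3-dibromo-4-hydroxy-5-methoxybenzaldehyde | COc1cc(C=O)c(Br)c(Br)c1O | intermediate
3 | 2,3-dibromo-4,5-dimethoxybenzaldehyde | COc1cc(C=O)c(Br)c(Br)c1OC | intermediate
4 | ethynylmagnesium bromide | C#C[Mg]Br | starting material
5 | bromomagnesium 1-(2,3-dibromo-4,5-dimethoxyphenyl)prop-2-yn-1-olate (racemic) | C#CC(O[Mg]Br)c1cc(OC)c(OC)c(Br)c1Br | intermediate (not isolated)
6 | 1-(2,3-dibromo-4,5-dimethoxyphenyl)prop-2-yn-1-yl acetate (racemic) | CC(=O)OC(C#C)c1cc(OC)c(OC)c(Br)c1Br | intermediate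
7 | 4-bromo-2-furaldehyde | O=Cc1cc(Br)co1 | starting material
8 | (4-bromofuran-2-yl)methanol | OCc1cc(Br)co1 | intermediate
9 | (4-methoxyfuran-2-yl)methanol | COc1coc(CO)c1 | intermediate
10 | 2-({[1-(2,3-dibromo-4,5-dimethoxyphenyl)prop-2-yn-1-yl]oxy}methyl)-4-methoxyfuran (racemic) | C#CC(OCc1cc(OC)co1)c1cc(OC)c(OC)c(Br)c1Br | intermediate
11 | {3-(2,3-dibromo-4,5-dimethoxyphenyl)-3-[(4-methoxyfuran-2-yl)methoxy]prop-1-yn-1-yl}lithium (racemic) | [Li]C#CC(OCc1cc(OC)co1)c1cc(OC)c(OC)c(Br)c1Br | intermediate (not isolated)
12 | 2-({[3-bromo-1-(2,3-dibromo-4,5-dimethoxyphenyl)prop-2-yn-1-yl]oxy}methyl)-4-methoxyfuran (racemic) | COc1coc(COC(C#CBr)c2cc(OC)c(OC)c(Br)c2Br)c1 | intermediate (key-step precursor)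
13 | 6-bromo-4-(2,3-dibromo-4,5-dimethoxyphenyl)-8-methoxy-3,10-dioxatricyclo[5.2.1.0(1,5)]deca-5,8-diene (oxanorbornadiene fused to a dihydrofuran; racemic diastereomer mixture) | COC1=CC23COC(c4cc(OC)c(OC)c(Br)c4Br)C2=C(Br)C1O3 | intermediate (not isolated)
14 | 7-bromo-1-(2,3-dibromo-4,5-dimethoxyphenyl)-5-methoxy-1,3-dihydroisobenzofuran-6-ol (racemic) | COc1cc2c(c(Br)c1O)C(c1cc(OC)c(OC)c(Br)c1Br)OC2 | intermediate (key-step product)
15 | 7-bromo-1-(2,3-dibromo-4,5-dimethoxyphenyl)-5-methoxy-1,3-dihydroisobenzofuran-6-yl acetate (racemic) | COc1cc2c(c(Br)c1OC(C)=O)C(c1cc(OC)c(OC)c(Br)c1Br)OC2 | intermediate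
16 | 2-bromo-3-[(2,3-dibromo-4,5-dimethoxyphenyl)methyl]-4-(hydroxymethyl)-6-methoxyphenyl acetate | COc1cc(CO)c(Cc2cc(OC)c(OC)c(Br)c2Br)c(Br)c1OC(C)=O | intermediate (not isolated)
17 | 2-bromo-3-[(2,3-dibromo-4,5-dimethoxyphenyl)methyl]-4-(hydroxymethyl)-6-methoxyphenol | COc1cc(CO)c(Cc2cc(OC)c(OC)c(Br)c2Br)c(Br)c1O | intermediate
18 | 3-bromo-5-(bromomethyl)-4-[(2,3-dibromo-4,5-dihydroxyphenyl)methyl]benzene-1,2-diol | Oc1cc(CBr)c(Cc2cc(O)c(O)c(Br)c2Br)c(Br)c1O | intermediate (not isolated)
19 | 3-bromo-4-[(2,3-dibromo-4,5-dihydroxyphenyl)methyl]-5-(hydroxymethyl)benzene-1,2-diol | Oc1cc(CO)c(Cc2cc(O)c(O)c(Br)c2Br)c(Br)c1O | intermediate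
20 | 5,5'-[oxybis(methylene)]bis{3-bromo-4-[(2,3-dibromo-4,5-dihydroxyphenyl)methyl]benzene-1,2-diol} (achiral) | Oc1cc(Cc2c(COCc3cc(O)c(O)c(Br)c3Cc3cc(O)c(O)c(Br)c3Br)cc(O)c(O)c2Br)c(Br)c(Br)c1O | target

**Summary**

Total step count: 12. Longest linear sequence: 10 steps (vanillin 1 to target 20 through steps 1, 2, 3, 6, 7, 8, 9, 10, 11 and 12); the furan branch (steps 4 and 5) joins at step 6.

Steps most likely to fail:

Step 8 (cycloaddition). The ring closure may be slower than thermal degradation of the substrate, through loss of the alkynyl bromine or polymerisation of the electron-rich furan before the [4+2] event. The fallback introduces the bromine after ring construction. It sets out from terminal alkyne 10, which is thermally more robust and is heated on its own (o-dichlorobenzene, 130–180 °C); the same furan–alkyne cycloaddition and bridge opening should give 1-(2,3-dibromo-4,5-dimethoxyphenyl)-5-methoxy-1,3-dihydroisobenzofuran-6-ol F1. NBS (1 equiv, CH2Cl2, −20 °C) then brominates ortho to the phenol at C7, the only free position ortho or para to the hydroxyl, and the route is rejoined at 14.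

Step 12 (dimerisation). Under acid equilibration the benzylic cation may be captured by phenolic oxygen or ring carbon, giving oligomers, or the ether may revert to the alcohol. The fallback replaces the equilibrium dehydration by an irreversible, acid-free cross-alkylation of two separately prepared halves. It sets out from 17: BBr3 demethylation as in step 11, but with an ice-water quench and immediate extraction, so that benzyl bromide 18 is isolated. Bromide 18 is then added slowly to one equivalent of alcohol 19 in dry THF at 0 °C with 2,6-di-tert-butyl-4-methylpyridine as a hindered HBr scavenger that does not deprotonate the phenols. Substitution by the primary hydroxyl should give the target 20 directly. This fallback makes no compound outside the compound list (entry F0).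

Step 6 (fragment coupling). The copper allenylidene may be attacked by C5 of the electron-rich furan instead of the hydroxyl (C-propargylation), or ionisation of the hindered ortho-bromoaryl acetate may be sluggish. The fallback is a classical Williamson ether synthesis. It sets out from 6, which is methanolysed (K2CO3, MeOH, rt) to 1-(2,3-dibromo-4,5-dimethoxyphenyl)prop-2-yn-1-ol F2. Separately, alcohol 9 is converted under neutral Appel conditions (CBr4, PPh3, 2,6-lutidine, CH2Cl2, −20 °C) into 2-(bromomethyl)-4-methoxyfuran F3, which is used at once as a cold solution. The sodium alkoxide of F2 (NaH, THF–DMF, 0 °C) is alkylated with F3, and the route is rejoined at 10.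

**Further compounds**

F1 | step 8 | 1-(2,3-dibromo-4,5-dimethoxyphenyl)-5-methoxy-1,3-dihydroisobenzofuran-6-ol (racemic) | COc1cc2c(cc1O)C(c1cc(OC)c(OC)c(Br)c1Br)OC2
F0 | step 12 | none | none
F2 | step 6 | 1-(2,3-dibromo-4,5-dimethoxyphenyl)prop-2-yn-1-ol (racemic) | C#CC(O)c1cc(OC)c(OC)c(Br)c1Br
F3 | step 6 | 2-(bromomethyl)-4-methoxyfuran | COc1coc(CBr)c1
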